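**Plan**

1. Numbering (daucane): five-membered ring C1–C5 (C1 quaternary with CH3, C4 with OH and isopropyl, C5–H); seven-membered ring C1, C5, C6 (O-aroyl), C7, C8 (CH3), C9, C10 (O-tigloyl).
2. Cuts: both ester C–O bonds; then C9 is excised from the seven-membered ring (bonds C8–C9 and C9–C10), leaving a trans-hydrindane with a C10 ketone and a CH3 on C8; then C8–CH3, C6–O/C5–H (hydroboration of C5=C6), C4=C5 (aldol condensation) and C1–C2 (Michael addition).
3. Enabling feature: C10 lies between the quaternary C1, which has no hydrogen, and C9, which is bonded to the methyl-bearing C8. A six-membered C10 ketone therefore enolises only towards C8, and a CH2 added across C8=C10 enters the ring when the shared C8–C10 bond breaks to the tertiary C8 radical.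
4. Forward order: six-membered ring (bought) → five-membered ring by aldol condensation → stereocentres set on the rigid hydrindane → six-to-seven ring expansion that also places C8=C9 and the C10 carbonyl → C10 reduction and acylation.
5. Stereochemistry: C1 from a chiral-imine Michael addition; C4–O, C5–H and C6–O from reagent attack on the face anti to the C1 methyl (epoxidation, then hydroboration); C10 from a reagent-controlled CBS reduction.

Key step: step 13

Remark: racemic 7-methyl-1,4-dioxaspiro[4.5]decan-8-one, 4-methylpent-1-en-3-one and tigloyl chloride are taken as catalogue compounds; "anti" and "syn" always refer to the face of the C1 methyl group.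

**Route**

Step 1
Reactants: 1 7-methyl-1,4-dioxaspiro[4.5]decan-8-one (racemic); 2 (S)-1-phenylethylamine; 3 4-methylpent-1-en-3-one (isopropyl vinyl ketone)
Product: 5 (S)-7-methyl-7-(4-methyl-3-oxopentyl)-1,4-dioxaspiro[4.5]decan-8-one, via imine 4 (not isolated)
Conditions: 2, TsOH (cat.), toluene, reflux (water separator); then 3, THF, 40 °C; then 20% aq. AcOH, rt
Reagents that add atoms: water (O)
Why: Deracemising Michael addition of the chiral imine: its more substituted secondary-enamine tautomer should add to the vinyl ketone in an aza-ene-like chair transition state on the face away from the phenyl group, setting the quaternary C1 at the methyl-bearing α-carbon, and hydrolysis returns the ketone and the amine.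

Step 2
Reactants: 5 (S)-7-methyl-7-(4-methyl-3-oxopentyl)-1,4-dioxaspiro[4.5]decan-8-one
Product: 7 (7aS)-7a-methyl-3-(propan-2-yl)-1,2,5,6-tetrahydro-4H-indene-4,7(7aH)-dione, via triketone 6 (not isolated)
Conditions: HCl (cat.), THF–H2O, rt; then KOH (0.5 equiv), MeOH, 50 °C
Reagents that add atoms: water (O)
Why: Ketal hydrolysis then intramolecular aldol condensation of C5 (α to the C6 ketone) onto the side-chain ketone C4 should close the five-membered ring (enolate attack, 5-exo-type) with the C4=C5 double bond, because this is the only aldol mode that can dehydrate to a conjugated enone and the others are reversible.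

Step 3
Reactants: 7 (7aS)-7a-methyl-3-(propan-2-yl)-1,2,5,6-tetrahydro-4H-indene-4,7(7aH)-dione
Product: 8 C10 ethylene ketal of 7 (enone carbonyl C6 free)
Conditions: ethane-1,2-diol, TsOH (cat.), benzene, reflux (water separator)
Reagents that add atoms: ethane-1,2-diol (OCCO)
Why: Acid-catalysed ketalisation should be selective for the saturated C10 ketone because the C6 carbonyl is deactivated by conjugation with the tetrasubstituted C4=C5 bond; the ketal shields C10 from hydrazine and borane.

Step 4
Reactants: 8 C10 ethylene ketal of 7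
Product: 9 C4–C5 epoxy ketone (epoxide oxygen anti to the C1 methyl)
Conditions: 30% H2O2, NaOH (cat.), MeOH, 0 °C → rt
Reagents that add atoms: hydrogen peroxide (OO)
Why: Weitz–Scheffer nucleophilic epoxidation: hydroperoxide should add to C4 and close onto C5 on the face anti to the angular C1 methyl, which sets the C4–O bond of the later tertiary alcohol.

Step 5
Reactants: 9 C4–C5 epoxy ketone
Product: 11 (1S,4S) tertiary allylic alcohol (C4–OH anti to the C1 methyl, C4 isopropyl, C5=C6, C10 dioxolane), via hydrazone 10 (not isolated)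
Conditions: N2H4·H2O, AcOH (cat.), MeOH, 0 °C → rt
Reagents that add atoms: none
Why: Wharton rearrangement: the C6 hydrazone opens the epoxide and the alkenyldiazene loses N2, giving the 1,3-transposed tertiary allylic alcohol with the C4–O bond retained and the double bond at C5=C6.

Step 6
Reactants: 11 (1S,4S) tertiary allylic alcohol
Product: 12 (1S,4S,5S,6S) trans-hydrindane diol (C5–H, C4–OH and C6–OH all anti to the C1 methyl; C10 dioxolane)
Conditions: BH3·THF, THF, 0 °C → rt; then NaOH, 30% H2O2, 0 °C → rt
Reagents that add atoms: hydrogen peroxide (OO)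
Why: Hydroboration–oxidation: borane should add syn across C5=C6 from the face anti to both the C1 methyl and the C4 isopropyl group, with boron on the less substituted C6, so that H-5 and the C6 hydroxyl are set together and the ring fusion becomes trans; oxidation proceeds with retention.

Step 7
Reactants: 13 4-hydroxybenzoic acid
Product: 15 4-[(triisopropylsilyl)oxy]benzoic acid, via silyl ester 14 (not isolated)
Conditions: i-Pr3SiCl (2.2 equiv), imidazole, DMF, rt; then AcOH–THF–H2O, rt
Reagents that add atoms: chlorotriisopropylsilane (CC(C)[Si](Cl)(C(C)C)C(C)C)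
Why: Silylation of both acidic groups followed by selective hydrolysis of the labile silyl ester leaves the robust aryl silyl ether (standard phenol protection).

Step 8
Reactants: 12 (1S,4S,5S,6S) trans-hydrindane diol; 15 4-[(triisopropylsilyl)oxy]benzoic acid
Product: 16 C6 4-[(triisopropylsilyl)oxy]benzoate of 12
Conditions: DCC, DMAP (cat.), CH2Cl2, 0 °C → rt
Reagents that add atoms: none
Why: Steglich esterification of the only secondary hydroxyl (C6) with retention; the tertiary C4 hydroxyl does not acylate under these conditions.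

Step 9
Reactants: 16 C6 4-[(triisopropylsilyl)oxy]benzoate of 12
Product: 17 (1S,4S,5S,6S) keto ester (free C10 ketone)
Conditions: TsOH (cat.), THF–H2O, 40 °C
Reagents that add atoms: water (O)
Why: Acid-catalysed hydrolysis of the dioxolane frees the C10 ketone; the esters, the aryl silyl ether and the tertiary alcohol should tolerate dilute TsOH.

Step 10
Reactants: 17 (1S,4S,5S,6S) keto ester
Product: 18 C8-methyl ketone (mixture of C8 epimers)
Conditions: LiN(SiMe3)2 (2.2 equiv), THF, −78 °C; MeI, −78 → −20 °C
Reagents that add atoms: iodomethane (CI)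
Why: The C10 ketone can enolise only towards C8 because C1 is quaternary, so enolate alkylation installs the C8 methyl regiospecifically; the C8 configuration is irrelevant because C8 becomes trigonal in step 13.

Step 11
Reactants: 18 C8-methyl ketone
Product: 19 bis(trimethylsilyl) compound (C8=C10 silyl enol ether, C4–O–SiMe3)
Conditions: Me3SiOTf, Et3N, CH2Cl2, 0 °C → rt
Reagents that add atoms: trimethylsilyl trifluoromethanesulfonate (C[Si](C)(C)OS(=O)(=O)C(F)(F)F)
Why: Soft enolisation gives the only possible (tetrasubstituted) silyl enol ether; the tertiary C4 hydroxyl is silylated at the same time, which protects it in steps 12 and 13.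

Step 12
Reactants: 19 bis(trimethylsilyl) compound
Product: 20 silyloxycyclopropane (CH2 = C9 bridging C8 and C10; 1-silyloxy-6-methylbicyclo[4.1.0]heptane unit, mixture of cyclopropane faces)
Conditions: ZnEt2, CH2I2, CH2Cl2, 0 °C → rt
Reagents that add atoms: diiodomethane (ICI)
Why: Simmons–Smith cyclopropanation of the electron-rich enol ether, the only C=C bond in the molecule; both new cyclopropane stereocentres are removed in the next step.

Step 13
Reactants: 20 silyloxycyclopropane
Product: 22 (1S,4S,5S,6S) cycloheptenone (C10 ketone, C8=C9, C8 methyl, C4–OH free), via chloro ketone 21 (not isolated)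
Conditions: FeCl3 (2.5 equiv), DMF, 0 °C → rt; then NaOAc, MeOH, 60 °C; 1 M HCl work-up
Reagents that add atoms: none
Why: FeCl3 oxidises the silyloxycyclopropane by one electron (with loss of Me3SiCl) to an oxygen-centred radical, whose β-scission breaks the C8–C10 bond shared by the three- and six-membered rings, so that C9 becomes a ring member and the ring grows from six to seven atoms with C10 as the ketone. The tertiary C8 radical takes chlorine from a second FeCl3 to give β-chloro ketone 21, and NaOAc removes HCl across C8–C9 through the C9 enolate to give the conjugated enone. The closest known reaction type is the Ito–Saegusa ring expansion of 1-silyloxybicyclo[n.1.0]alkanes, here on a 6-methyl case. No ring is closed by cyclisation in this step; the seven-membered ring arises by fragmentation-type enlargement of the six-membered ring when the cyclopropane made in step 12 opens. No stereocentre is created (C8 and C10 become trigonal), and C1, C4, C5 and C6 are untouched because the only carbon α to the new ketone besides C9 is the quaternary C1. The step needs cleavage of the internal rather than the external (C9–C10) cyclopropane bond, secured by the methyl group that makes the C8 radical tertiary, and elimination towards C9 rather than C7 or the methyl, secured by the acidity of the C9–H bonds α to the carbonyl.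

Step 14
Reactants: 22 (1S,4S,5S,6S) cycloheptenone
Product: 23 (1S,4S,5S,6S,10R) allylic alcohol (C10–OH anti to the C1 methyl)
Conditions: (S)-1-methyl-3,3-diphenyl-tetrahydro-1H,3H-pyrrolo[1,2-c][1,3,2]oxazaborole (20 mol %), BH3·SMe2, THF, −40 °C; MeOH quench
Reagents that add atoms: none
Why: Corey–Bakshi–Shibata reduction: reagent-controlled 1,2-hydride delivery with the quaternary C1 side as the large group should give the (10R) alcohol from the (S)-catalyst.

Step 15
Reactants: 23 (1S,4S,5S,6S,10R) allylic alcohol; 24 (E)-2-methylbut-2-enoyl chloride (tigloyl chloride)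
Product: 25 O-triisopropylsilyl ether of the target
Conditions: DMAP, pyridine, CH2Cl2, 0 → 40 °C
Reagents that add atoms: none
Why: DMAP-catalysed acylation of the secondary allylic C10 hydroxyl by the acid chloride; the tertiary C4 hydroxyl is inert and the (E) geometry of the tigloyl group is retained.

Step 16
Reactants: 25 O-triisopropylsilyl ether of the target
Product: 26 target, (1S,4S,5S,6S,10R)-dauc-8-ene-4,6,10-triol 6-(4-hydroxybenzoate) 10-[(E)-2-methylbut-2-enoate]
Conditions: Bu4NF, AcOH, THF, 0 °C
Reagents that add atoms: none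
Why: Fluoride cleaves the aryl Si–O bond, buffered with AcOH so that neither ester migrates or hydrolyses, and frees the phenol.

**Compound list**

1 | 7-methyl-1,4-dioxaspiro[4.5]decan-8-one (racemic) | O=C1CCC2(OCCO2)CC1C | starting material
2 | (S)-1-phenylethylamine | C[C@H](N)c1ccccc1 | starting material
3 | 4-methylpent-1-en-3-one | C=CC(=O)C(C)C | starting material
4 | (S)-N-(7-methyl-1,4-dioxaspiro[4.5]decan-8-ylidene)-1-phenylethylamine | C[C@H](N=C1CCC2(OCCO2)CC1C)c1ccccc1 | intermediate (not isolated)
5 | (S)-7-methyl-7-(4-methyl-3-oxopentyl)-1,4-dioxaspiro[4.5]decan-8-one | O=C1CCC2(OCCO2)C[C@]1(C)CCC(=O)C(C)C | intermediate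
6 | (S)-2-methyl-2-(4-methyl-3-oxopentyl)cyclohexane-1,4-dione | O=C1CCC(=O)C[C@]1(C)CCC(=O)C(C)C | intermediate (not isolated)
7 | (7aS)-7a-methyl-3-(propan-2-yl)-1,2,5,6-tetrahydro-4H-indene-4,7(7aH)-dione | O=C1CCC(=O)C2=C(C(C)C)CC[C@]12C | intermediate
8 | C10 ethylene ketal of 7 | C12(OCCO2)CCC(=O)C3=C(C(C)C)CC[C@]13C | intermediate
9 | C4–C5 epoxide of 8, oxygen anti to the C1 methyl | C12(OCCO2)CCC(=O)[C@@]34O[C@]3(C(C)C)CC[C@]14C | intermediate
10 | C6 hydrazone of 9 | C12(OCCO2)CCC(=NN)[C@@]34O[C@]3(C(C)C)CC[C@]14C | intermediate (not isolated)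
11 | (1S,4S) tertiary allylic alcohol: C4–OH, C4 isopropyl, C5=C6, C10 dioxolane | C12(OCCO2)CCC=C3[C@]1(C)CC[C@]3(O)C(C)C | intermediate
12 | (1S,4S,5S,6S) trans-hydrindane diol: C4–OH, C6–OH, C5–H anti to the C1 methyl, C10 dioxolane | C12(OCCO2)CC[C@H](O)[C@@H]3[C@]1(C)CC[C@]3(O)C(C)C | intermediate
13 | 4-hydroxybenzoic acid | OC(=O)c1ccc(O)cc1 | starting material
14 | triisopropylsilyl 4-[(triisopropylsilyl)oxy]benzoate | CC(C)[Si](OC(=O)c1ccc(O[Si](C(C)C)(C(C)C)C(C)C)cc1)(C(C)C)C(C)C | intermediate (not isolated)
15 | 4-[(triisopropylsilyl)oxy]benzoic acid | OC(=O)c1ccc(O[Si](C(C)C)(C(C)C)C(C)C)cc1 | intermediate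
16 | C6 4-[(triisopropylsilyl)oxy]benzoate of 12 | C12(OCCO2)CC[C@H](OC(=O)c4ccc(O[Si](C(C)C)(C(C)C)C(C)C)cc4)[C@@H]3[C@]1(C)CC[C@]3(O)C(C)C | intermediate
17 | (1S,4S,5S,6S) keto ester, C10 ketone | O=C1CC[C@H](OC(=O)c4ccc(O[Si](C(C)C)(C(C)C)C(C)C)cc4)[C@@H]3[C@]1(C)CC[C@]3(O)C(C)C | intermediate
18 | C8-methyl ketone (C8 epimers) | O=C1C(C)C[C@H](OC(=O)c4ccc(O[Si](C(C)C)(C(C)C)C(C)C)cc4)[C@@H]3[C@]1(C)CC[C@]3(O)C(C)C | intermediate
19 | C8=C10 trimethylsilyl enol ether with C4–O–SiMe3 | C[Si](C)(C)OC1=C(C)C[C@H](OC(=O)c4ccc(O[Si](C(C)C)(C(C)C)C(C)C)cc4)[C@@H]3[C@]1(C)CC[C@]3(O[Si](C)(C)C)C(C)C | intermediate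
20 | silyloxycyclopropane, CH2 (C9) across C8–C10 | C[Si](C)(C)OC12CC2(C)C[C@H](OC(=O)c4ccc(O[Si](C(C)C)(C(C)C)C(C)C)cc4)[C@@H]3[C@]1(C)CC[C@]3(O[Si](C)(C)C)C(C)C | intermediate
21 | β-chloro cycloheptanone, C8 (CH3)(Cl) | O=C1CC(C)(Cl)C[C@H](OC(=O)c4ccc(O[Si](C(C)C)(C(C)C)C(C)C)cc4)[C@@H]3[C@]1(C)CC[C@]3(O[Si](C)(C)C)C(C)C | intermediate (not isolated)
22 | (1S,4S,5S,6S) cycloheptenone: C10 ketone, C8=C9, C4–OH | O=C1C=C(C)C[C@H](OC(=O)c4ccc(O[Si](C(C)C)(C(C)C)C(C)C)cc4)[C@@H]3[C@]1(C)CC[C@]3(O)C(C)C | intermediate
23 | (1S,4S,5S,6S,10R) allylic alcohol | O[C@@H]1C=C(C)C[C@H](OC(=O)c4ccc(O[Si](C(C)C)(C(C)C)C(C)C)cc4)[C@@H]3[C@]1(C)CC[C@]3(O)C(C)C | intermediate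
24 | (E)-2-methylbut-2-enoyl chloride | C/C=C(\C)C(=O)Cl | starting material
25 | O-triisopropylsilyl ether of the target | C/C=C(\C)C(=O)O[C@@H]1C=C(C)C[C@H](OC(=O)c4ccc(O[Si](C(C)C)(C(C)C)C(C)C)cc4)[C@@H]3[C@]1(C)CC[C@]3(O)C(C)C | intermediate
26 | (1S,4S,5S,6S,10R)-dauc-8-ene-4,6,10-triol 6-(4-hydroxybenzoate) 10-[(E)-2-methylbut-2-enoate] | C/C=C(\C)C(=O)O[C@@H]1C=C(C)C[C@H](OC(=O)c2ccc(O)cc2)[C@@H]2[C@]1(C)CC[C@]2(O)C(C)C | target

**Step count and risks**

Total: 16 steps. Longest linear sequence: 15 steps (steps 1–6 and 8–16); step 7 is a one-step side branch.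

Steps most likely to fail:

- **Step 13 (with its precursor step 12).** The fully substituted, hindered silyloxycyclopropane may resist one-electron oxidation or fragment at the external bond, and the Lewis-acidic iron salt may strip the silyl ethers before fragmentation. The fallback sets out from 17 and returns at 22. One-carbon homologation of the C10 ketone with Me3SiCHN2/AlMe3 (CH2Cl2, −78 °C; the less substituted C8 should migrate) and acidic protodesilylation should give the ring-enlarged cycloheptanone F1. Dehydrogenation with IBX, where enolisation is again possible only towards the new C9, should give the cycloheptenone F2. Me2CuLi/Me3SiCl should add the C8 methyl and trap the enolate as the bis-silyl enol ether F3. Pd(OAc)2 (Saegusa–Ito oxidation) followed by dilute acid should restore the C8=C9 double bond and give 22.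

- **Step 5.** Hydrazone formation at the hindered C6 carbonyl may be slow, and the alkenyl intermediate may be diverted (reduction or elimination instead of clean transposition). The fallback sets out from 9 and returns at 16. SmI2 in THF/MeOH at −90 °C should cleave the C5–O bond of the epoxy ketone to the β-hydroxy ketone F4, the samarium enolate being protonated at C5 on the face anti to the C1 methyl and the C4 isopropyl group. LiBH(s-Bu)3 at −78 °C should reduce the C6 ketone from the same open face to the C6-epimeric alcohol F5 (hydroxyl syn to the methyl). Mitsunobu esterification with acid 15 (DIAD, PPh3) should invert C6 and give 16.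

- **Step 14.** Facial selectivity may be poor, because hydride has to enter on the face that carries the C1 methyl and substrate bias may oppose the catalyst. The fallback sets out from 22 and returns at 25. Luche reduction (NaBH4, CeCl3·7H2O, MeOH) should deliver hydride anti to the methyl and give the C10-epimeric allylic alcohol F6. A Mitsunobu reaction with tiglic acid (DIAD, PPh3) should then install the tigloyl ester with inversion and give 25.

**Further compounds**

F1 | step 13 | ring-enlarged cycloheptanone (C10 ketone, C9 and C8 both CH2) | O=C1CCC[C@H](OC(=O)c4ccc(O[Si](C(C)C)(C(C)C)C(C)C)cc4)[C@@H]3[C@]1(C)CC[C@]3(O)C(C)C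
F2 | step 13 | cycloheptenone without the C8 methyl (C10 ketone, C8=C9) | O=C1C=CC[C@H](OC(=O)c4ccc(O[Si](C(C)C)(C(C)C)C(C)C)cc4)[C@@H]3[C@]1(C)CC[C@]3(O)C(C)C
F3 | step 13 | C9=C10 trimethylsilyl enol ether with C8 methyl and C4–O–SiMe3 | C[Si](C)(C)OC1=CC(C)C[C@H](OC(=O)c4ccc(O[Si](C(C)C)(C(C)C)C(C)C)cc4)[C@@H]3[C@]1(C)CC[C@]3(O[Si](C)(C)C)C(C)C
F4 | step 5 | β-hydroxy ketone (C4–OH, C5–H anti to the C1 methyl, C6 ketone, C10 dioxolane) | C12(OCCO2)CCC(=O)[C@@H]3[C@]1(C)CC[C@]3(O)C(C)C
F5 | step 5 | C6-epimer of 12 (C6–OH syn to the C1 methyl) | C12(OCCO2)CC[C@@H](O)[C@@H]3[C@]1(C)CC[C@]3(O)C(C)C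
F6 | step 14 | C10-epimer of 23 (C10–OH syn to the C1 methyl) | O[C@H]1C=C(C)C[C@H](OC(=O)c4ccc(O[Si](C(C)C)(C(C)C)C(C)C)cc4)[C@@H]3[C@]1(C)CC[C@]3(O)C(C)C
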